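The tetrahydrofuran ring (O1, C2 aryl, C3 CH2OH, C4 aroyl, C5 H2) is cut at C2–C3 and O1–C5. This leaves 3,4,5-trimethoxybenzaldehyde and the three-carbon unit C3–C4–C5. The feature exploited is that the aroyl group sits on C4, the central carbon of that unit. In a 2-aroylallylboronate C3 is the nucleophilic γ-carbon. Once it has attacked the aldehyde, the double bond moves to C4=C5, an enone that captures the new alkoxide oxygen at C5. One flask thus joins both halves of the lignan in a formal [3+2] annulation and sets C2, C3 and C4. The precursor is an acyclic, achiral (E)-allylboronate with the silyl-protected hydroxymethyl group on C3.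

Key step: step 4

Assumption: the sense of induction of the chiral phosphoric acid is carried over from crotyl pinacolboronates, where the (R)-acid directs attack to the Re face of aromatic aldehydes, so the (S)-acid is chosen for the Si face needed here; if the substituted boronate reverses the sense, the antipodal acid is used.

Step 1
Reactants: 1 3',4',5'-trimethoxyacetophenone
Product: 2 1-(3,4,5-trimethoxyphenyl)prop-2-en-1-one
Conditions: (CH2O)n, i-Pr2NH·CF3CO2H (1 equiv), CF3CO2H (10 mol %), THF, reflux
Reagents that add atoms: formaldehyde (from paraformaldehyde), C=O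
Why: Mannich condensation of the methyl ketone with the iminium ion from formaldehyde and the ammonium salt, followed by β-elimination of the amine (direct α-methylenation), is an established entry to aryl vinyl ketones and forms no stereocentre.

Step 2
Reactants: 2 1-(3,4,5-trimethoxyphenyl)prop-2-en-1-one; 3 (tert-butyldimethylsilyloxy)acetaldehyde
Product: 5 4-(tert-butyldimethylsilyloxy)-3-hydroxy-2-[(pinacolboryl)methyl]-1-(3,4,5-trimethoxyphenyl)butan-1-one (racemic mixture of diastereomers), via O-pinacolboryl aldolate 4 (not isolated)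
Conditions: B2pin2 (1.1 equiv), CuCl (5 mol %), NaOt-Bu (7 mol %), 1,1'-bis(diphenylphosphino)ferrocene (5 mol %), THF, −20 °C, slow addition of 2; then aq NH4Cl
Reagents that add atoms: bis(pinacolato)diboron, CC1(C)OB(B2OC(C)(C)C(C)(C)O2)OC1(C)C
Why: In this copper-catalysed three-component borylative aldol reaction the boryl-copper species adds to the terminal carbon of the vinyl ketone, the copper enolate is trapped by the α-oxygenated aldehyde, B2pin2 turns over the copper aldolate, and the two new stereocentres need no control because step 3 erases both.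

Step 3
Reactants: 5 β-boryl aldol
Product: 7 (E)-4-(tert-butyldimethylsilyloxy)-2-[(pinacolboryl)methyl]-1-(3,4,5-trimethoxyphenyl)but-2-en-1-one (CH2OTBS cis to CH2B and trans to the aroyl group), via mesylate 6 (not isolated)
Conditions: MsCl (1.3 equiv), Et3N (4 equiv), CH2Cl2, 0 °C → rt
Reagents that add atoms: none
Why: Mesylation and E1cB elimination through the ketone enolate should give the enone in which allylic strain keeps the aroyl group and the CH2OTBS group trans, which is the geometry that step 4 translates into the 2,3-cis ring.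

Step 4
Reactants: 7 (E)-allylboronate; 8 3,4,5-trimethoxybenzaldehyde
Product: 11 {(3R,4S,5S)-4-[(tert-butyldimethylsilyloxy)methyl]-5-(3,4,5-trimethoxyphenyl)oxolan-3-yl}(3,4,5-trimethoxyphenyl)methanone, via homoallyl borate 9 (not isolated), via homoallylic alcohol 10 (not isolated)
Conditions: (S)-3,3'-bis(2,4,6-triisopropylphenyl)-1,1'-binaphthyl-2,2'-diyl hydrogen phosphate (10 mol %), 4 Å MS, toluene, 0 °C → rt; then MeOH (5 equiv), 1,8-diazabicyclo[5.4.0]undec-7-ene (0.5 equiv), 0 °C → rt, same flask
Reagents that add atoms: none
Why: Proposed new method: the chiral phosphoric acid hydrogen-bonds to the pseudo-axial oxygen of the dioxaborolane and to the formyl C–H, C3 of 7 attacks the Si face of 8 through a closed six-membered chair (C2–C3 bond), the double bond moves to C4=C5 to give borate 9, methanol frees alcohol 10, and its amidine-activated oxygen adds to C5 of the unveiled aryl enone (O1–C5 bond) before the enolate is protonated at C4. The closest known reaction types are the chiral-phosphoric-acid-catalysed crotylboration of aromatic aldehydes and the acid-catalysed allylboration with 2-alkoxycarbonylallylboronates, which ends in lactonisation to α-methylene-γ-butyrolactones; new here are the 2-aroyl group on the boronate and conjugate addition as the terminating event. The tetrahydrofuran closes in the 5-endo-trig mode, which is geometrically unfavourable but reversible and precedented for homoallylic alkoxides with a sulfonyl acceptor on the internal alkene carbon, and the saturated ether ketone is the thermodynamic sink, whereas hemiketal formation at the ketone is only a reversible resting state. C2 is controlled by the catalyst (facial choice on the aldehyde), C3 by the alkene geometry of 7 (CH2OTBS cis to CH2B sits axial in the chair, which gives the syn alcohol and hence the 2,3-cis ring), and C4 by equilibration through the enolate, which places the aroyl group trans to the C3 side chain. The step needs three selectivities: aldehyde over aryl ketone, secured by the much lower reactivity of ketones toward pinacol allylboronates; a negligible uncatalysed background, secured by the electron-poor boronate; and a single oxygen nucleophile, secured by the silyl ether on the other hydroxyl.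

Step 5
Reactants: 11 silyl ether of the target
Product: 12 [(3R,4S,5S)-4-(hydroxymethyl)-5-(3,4,5-trimethoxyphenyl)oxolan-3-yl](3,4,5-trimethoxyphenyl)methanone (ring numbering of the overview: 2S,3S,4R; 2,3-cis, 3,4-trans)
Conditions: HF·pyridine, pyridine, THF, 0 °C → rt
Reagents that add atoms: none
Why: Fluoride cleavage of the primary silyl ether in a weakly acidic buffered medium generates no enolate, so retro-oxa-Michael opening, re-closure through the freed hydroxyl and C4 epimerisation should all be avoided and the three stereocentres stay untouched.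

Compound list
1 | 3',4',5'-trimethoxyacetophenone | CC(=O)c1cc(OC)c(OC)c(OC)c1 | starting material
2 | 1-(3,4,5-trimethoxyphenyl)prop-2-en-1-one | C=CC(=O)c1cc(OC)c(OC)c(OC)c1 | intermediate
3 | (tert-butyldimethylsilyloxy)acetaldehyde | O=CCO[Si](C)(C)C(C)(C)C | starting material
4 | O-pinacolboryl aldolate of 5 (racemic diastereomer mixture, not isolated) | CC1(C)OB(CC(C(=O)c2cc(OC)c(OC)c(OC)c2)C(CO[Si](C)(C)C(C)(C)C)OB2OC(C)(C)C(C)(C)O2)OC1(C)C | intermediate
5 | 4-(tert-butyldimethylsilyloxy)-3-hydroxy-2-[(pinacolboryl)methyl]-1-(3,4,5-trimethoxyphenyl)butan-1-one (racemic diastereomer mixture) | CC1(C)OB(CC(C(=O)c2cc(OC)c(OC)c(OC)c2)C(O)CO[Si](C)(C)C(C)(C)C)OC1(C)C | intermediate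
6 | methanesulfonate of 5 (not isolated) | CC1(C)OB(CC(C(=O)c2cc(OC)c(OC)c(OC)c2)C(CO[Si](C)(C)C(C)(C)C)OS(C)(=O)=O)OC1(C)C | intermediate
7 | (E)-4-(tert-butyldimethylsilyloxy)-2-[(pinacolboryl)methyl]-1-(3,4,5-trimethoxyphenyl)but-2-en-1-one | CC1(C)OB(C/C(C(=O)c2cc(OC)c(OC)c(OC)c2)=C\CO[Si](C)(C)C(C)(C)C)OC1(C)C | intermediate
8 | 3,4,5-trimethoxybenzaldehyde | COc1cc(C=O)cc(OC)c1OC | starting material
9 | pinacolboryl ether of (3S,4S)-alcohol 10 (not isolated) | CC1(C)OB(O[C@H](c2cc(OC)c(OC)c(OC)c2)[C@@H](C(=C)C(=O)c2cc(OC)c(OC)c(OC)c2)CO[Si](C)(C)C(C)(C)C)OC1(C)C | intermediate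
10 | (3S,4S)-3-[(tert-butyldimethylsilyloxy)methyl]-4-hydroxy-2-methylidene-1,4-bis(3,4,5-trimethoxyphenyl)butan-1-one (syn, not isolated) | O[C@H](c1cc(OC)c(OC)c(OC)c1)[C@@H](C(=C)C(=O)c1cc(OC)c(OC)c(OC)c1)CO[Si](C)(C)C(C)(C)C | intermediate
11 | {(3R,4S,5S)-4-[(tert-butyldimethylsilyloxy)methyl]-5-(3,4,5-trimethoxyphenyl)oxolan-3-yl}(3,4,5-trimethoxyphenyl)methanone | COc1cc(C(=O)[C@H]2CO[C@H](c3cc(OC)c(OC)c(OC)c3)[C@@H]2CO[Si](C)(C)C(C)(C)C)cc(OC)c1OC | intermediate
12 | [(3R,4S,5S)-4-(hydroxymethyl)-5-(3,4,5-trimethoxyphenyl)oxolan-3-yl](3,4,5-trimethoxyphenyl)methanone | COc1cc(C(=O)[C@H]2CO[C@H](c3cc(OC)c(OC)c(OC)c3)[C@@H]2CO)cc(OC)c1OC | target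

Total step count: 5. Longest linear sequence: 5 steps (1 → 2 → 5 → 7 → 11 → 12).

Steps most likely to fail

Step 4. The acyl group lowers the nucleophilicity of the allylboronate. The acid-bound pathway may therefore stall or lose facial selectivity.

The fallback sets out from 7 and 8 and comes back at 11. It gives up catalyst control in favour of a racemic union followed by resolution.
- The allylboration is run under Sc(OTf)3 (10 mol %, CH2Cl2, rt), the known Lewis-acid acceleration of acceptor-substituted allylboronates.
- The same closure with methanol and 1,8-diazabicyclo[5.4.0]undec-7-ene follows in the flask.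
- The syn relationship is still fixed by the alkene geometry.
- Besides 9, 10 and 11 this forms the mirror-image borate F1, the mirror-image alcohol F2 and the enantiomeric silyl ether F3.
- 11 is parted from its enantiomer by preparative chromatography on a chiral stationary phase (amylose tris(3,5-dimethylphenylcarbamate), supercritical CO2/MeOH) and re-enters at step 5.

Step 2. The boryl-copper species may add to the aldehyde carbonyl. Alternatively, the enolate may add to a second molecule of vinyl ketone before the aldehyde intercepts it.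

The fallback sets out from 2 and comes back at 5. It separates the two bond formations.
- Conjugate borylation of 2 with methanol as proton source (CuCl, NaOt-Bu, 1,1'-bis(diphenylphosphino)ferrocene, B2pin2, MeOH, THF) gives 3-(pinacolboryl)-1-(3,4,5-trimethoxyphenyl)propan-1-one F4.
- F4 is converted into its preformed lithium enolate (LiN(SiMe3)2, THF, −78 °C) and added to 3 in a directed aldol reaction.

Step 3. Loss of the mesylate may give poor control of the alkene geometry, or the base may shift the double bond toward the silyloxy-bearing carbon. Either erodes the 2,3-cis selectivity of step 4.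

The fallback sets out from 2 and 3 and comes back at 7. It makes the trisubstituted alkene by allylic substitution instead of dehydration.
- A halo-aldol reaction (TiCl4, n-Bu4NI, CH2Cl2, −78 °C) gives the iodo aldol F5.
- Dehydroiodination with Et3N gives the Morita–Baylis–Hillman-type allylic alcohol F6. This route avoids amine-induced dimerisation of the aryl vinyl ketone.
- Boc2O with catalytic 4-(dimethylamino)pyridine gives the tert-butyl carbonate F7.
- Copper-catalysed SN2' borylation (CuCl, 4,5-bis(diphenylphosphino)-9,9-dimethylxanthene, KOt-Bu, B2pin2, THF, 0 °C) delivers 7 by addition–elimination.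

Further compounds
F1 | step 4 | pinacolboryl ether of the (3R,4R)-alcohol, mirror image of 9 | CC1(C)OB(O[C@@H](c2cc(OC)c(OC)c(OC)c2)[C@H](C(=C)C(=O)c2cc(OC)c(OC)c(OC)c2)CO[Si](C)(C)C(C)(C)C)OC1(C)C
F2 | step 4 | (3R,4R)-3-[(tert-butyldimethylsilyloxy)methyl]-4-hydroxy-2-methylidene-1,4-bis(3,4,5-trimethoxyphenyl)butan-1-one, mirror image of 10 | O[C@@H](c1cc(OC)c(OC)c(OC)c1)[C@H](C(=C)C(=O)c1cc(OC)c(OC)c(OC)c1)CO[Si](C)(C)C(C)(C)C
F3 | step 4 | {(3S,4R,5R)-4-[(tert-butyldimethylsilyloxy)methyl]-5-(3,4,5-trimethoxyphenyl)oxolan-3-yl}(3,4,5-trimethoxyphenyl)methanone, enantiomer of 11 | COc1cc(C(=O)[C@@H]2CO[C@@H](c3cc(OC)c(OC)c(OC)c3)[C@H]2CO[Si](C)(C)C(C)(C)C)cc(OC)c1OC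
F4 | step 2 | 3-(pinacolboryl)-1-(3,4,5-trimethoxyphenyl)propan-1-one | CC1(C)OB(CCC(=O)c2cc(OC)c(OC)c(OC)c2)OC1(C)C
F5 | step 3 | 4-(tert-butyldimethylsilyloxy)-3-hydroxy-2-(iodomethyl)-1-(3,4,5-trimethoxyphenyl)butan-1-one (racemic; stereocentres erased on the way to 7) | O=C(c1cc(OC)c(OC)c(OC)c1)C(CI)C(O)CO[Si](C)(C)C(C)(C)C
F6 | step 3 | 4-(tert-butyldimethylsilyloxy)-3-hydroxy-2-methylidene-1-(3,4,5-trimethoxyphenyl)butan-1-one (racemic) | C=C(C(=O)c1cc(OC)c(OC)c(OC)c1)C(O)CO[Si](C)(C)C(C)(C)C
F7 | step 3 | tert-butyl carbonate of F6 (racemic) | C=C(C(=O)c1cc(OC)c(OC)c(OC)c1)C(CO[Si](C)(C)C(C)(C)C)OC(=O)OC(C)(C)C
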